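**Assumptions.** The target has no stereocentres: the quaternary carbon carries two methyls and a vinyl group, so it is achiral. The only stereo-element is the E-enone, which is set thermodynamically in Step 5. I also assume the less hindered OH of 3-methoxycatechol (the one remote from OMe) is alkylated preferentially in Step 1.

## Retrosynthetic overview
- No rings are formed; both aromatic rings come from commercial materials (3-methoxycatechol and 4'-hydroxyacetophenone).
- The E-enone is disconnected by Claisen–Schmidt condensation into a protected polyoxygenated benzaldehyde and 4'-hydroxyacetophenone.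
- The CHO is installed late, by ortho-lithiation/formylation of a bis-MOM arene; the OMe is the only free ortho-directing site, which fixes the position.
- The arene's 1,1-dimethylallyl (reverse-prenyl) quaternary carbon is made by a boron-templated ortho-Claisen of a mono-prenyl ether of commercial 3-methoxycatechol (the proposed new step). The second ortho position is blocked by the free OH, so the regiochemistry is inherent.

## Route

**Step 1**
Reactants: 1 (3-methoxycatechol), 2 (prenyl bromide)
Product: 3 (2-methoxy-6-[(3-methylbut-2-en-1-yl)oxy]phenol)
Conditions: 2 (1.0 equiv), K2CO3 (1.0 equiv), KI (cat.), acetone, 0 → 25 °C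
Reagents that add atoms: prenyl bromide, CC(C)=CCBr
Why: Williamson O-alkylation occurs at the less hindered OH remote from OMe, and the central OH, flanked by OMe and OH, is left free; the regioisomer and diether are removed by chromatography.

**Step 2**
Reactants: 3, 4 (dichloro(phenyl)borane)
Product: 5 (3-methoxy-6-(2-methylbut-3-en-2-yl)benzene-1,2-diol)
Conditions: 4 (1.2 equiv), 2,6-di-tert-butyl-4-methylpyridine (1.3 equiv), CH2Cl2, −78 → 0 °C; then 1 M aq. NaOH/THF, 0 °C, 10 min; then sat. aq. NH4Cl (to pH ~5)
Reagents that add atoms: none (the PhB unit is removed on hydrolysis)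
Why: Proposed new method: PhBCl2 esterifies the free OH and is chelated by the adjacent O-prenyl oxygen, forming a five-membered boron–oxonium that makes the prenyl aryl ether a much better [3,3] partner, so a chair-like aromatic Claisen delivers the CMe2 terminus (not the CH2 terminus) to the only free ortho carbon at ≤0 °C. Tautomerisation gives the catechol phenylboronate, which the aqueous base hydrolyses to the free catechol. The closest known reactions are BCl3/Et2AlCl-accelerated Claisen of aryl allyl ethers and the thermal Claisen of aryl prenyl ethers. The thermal version needs ~180 °C and gives normal-prenyl and dihydrobenzofuran by-products, and the new feature is that a neighbouring catechol OH serves as a removable boron tether.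

**Step 3**
Reactants: 5, 6 (chloromethyl methyl ether, MOMCl)
Product: 7 (1-(2-methylbut-3-en-2-yl)-3-methoxy... i.e. 2,3-bis(methoxymethoxy)-4-(2-methylbut-3-en-2-yl)-1-methoxybenzene)
Conditions: NaH (3 equiv), 6 (3 equiv), DMF, 0 → 25 °C
Reagents that add atoms: MOMCl, ClCOC
Why: Double Williamson-type acetal protection of the catechol (NaH ensures reaction of the OH next to the quaternary carbon) masks the oxidation-prone catechol and provides directing and protecting groups for the lithiation in Step 4.

**Step 4**
Reactants: 7, 8 (DMF)
Product: 9 (2-methoxy-3,4-bis(methoxymethoxy)-5-(2-methylbut-3-en-2-yl)benzaldehyde)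
Conditions: n-BuLi (1.3 equiv), TMEDA (1.3 equiv), THF, −78 → −20 °C; then 8 (3 equiv), −78 → 0 °C
Reagents that add atoms: DMF, CN(C)C=O (supplies the CHO carbon)
Why: Directed ortho-metalation occurs at the only ring C–H ortho to an oxygen substituent (ortho to OMe, para to OMOM), and DMF quench (Bouveault formylation) gives the aldehyde.

**Step 5**
Reactants: 9, 10 (4'-hydroxyacetophenone)
Product: 11 (the bis-MOM chalcone, E)
Conditions: KOH (4 equiv), EtOH/H2O, 25 → 50 °C, 24 h
Reagents that add atoms: none (10 is a reactant)
Why: Claisen–Schmidt (aldol) condensation with dehydration gives the thermodynamically favoured E-enone; excess base covers the free 4'-phenol, and the MOM ethers, OMe and vinyl group are base-stable.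

**Step 6**
Reactants: 11
Product: 12 (target)
Conditions: 3 M aq. HCl, MeOH/THF (1:1), 40 °C, 6 h
Reagents that add atoms: none (water is consumed; MOM is lost as CH2O/MeOH)
Why: Acid-catalysed acetal hydrolysis removes both aryl MOM ethers under conditions the E-enone and the unactivated terminal vinyl group tolerate, and no stereocentre is affected.

## Compound list
1 | 3-methoxycatechol | COc1cccc(O)c1O | starting material
2 | prenyl bromide | CC(C)=CCBr | starting material
3 | 2-methoxy-6-[(3-methylbut-2-en-1-yl)oxy]phenol | COc1cccc(OCC=C(C)C)c1O | intermediate
4 | dichloro(phenyl)borane | ClB(Cl)c1ccccc1 | starting material (reagent)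
5 | 3-methoxy-6-(2-methylbut-3-en-2-yl)benzene-1,2-diol | COc1ccc(C(C)(C)C=C)c(O)c1O | intermediate
6 | chloromethyl methyl ether | ClCOC | starting material (reagent)
7 | 1-methoxy-2,3-bis(methoxymethoxy)-4-(2-methylbut-3-en-2-yl)benzene | C=CC(C)(C)c1ccc(OC)c(OCOC)c1OCOC | intermediate
8 | N,N-dimethylformamide | CN(C)C=O | starting material (reagent)
9 | 2-methoxy-3,4-bis(methoxymethoxy)-5-(2-methylbut-3-en-2-yl)benzaldehyde | C=CC(C)(C)c1cc(C=O)c(OC)c(OCOC)c1OCOC | intermediate
10 | 4'-hydroxyacetophenone | CC(=O)c1ccc(O)cc1 | starting material
11 | (E)-1-(4-hydroxyphenyl)-3-[2-methoxy-3,4-bis(methoxymethoxy)-5-(2-methylbut-3-en-2-yl)phenyl]prop-2-en-1-one | C=CC(C)(C)c1cc(/C=C/C(=O)c2ccc(O)cc2)c(OC)c(OCOC)c1OCOC | intermediate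
12 | (E)-3-[5-(2-methylbut-3-en-2-yl)-3,4-dihydroxy-2-methoxyphenyl]-1-(4-hydroxyphenyl)prop-2-en-1-one (IN0234) | C=CC(C)(C)c1cc(/C=C/C(=O)c2ccc(O)cc2)c(OC)c(O)c1O | target

## Totals
Total steps: 6. Longest linear sequence: 6 (1 → 3 → 5 → 7 → 9 → 11 → 12).

## Three steps most likely to fail
1. **Step 2 (proposed new boron-templated Claisen).** The boron-oxonium may ionise to a prenyl cation, giving normal-prenyl or chroman by-products, or the boronate may resist hydrolysis.
   - Fallback (known chemistry, different approach): make 1,2-bis-MOM-3-methoxybenzene from 1 and MOMCl, lithiate ortho to the stronger OMOM director (the C4 position), and quench with I2. Then do a Pd-catalysed α-selective allyl–aryl Suzuki coupling with prenyl-Bpin to give 7 directly, bypassing 3 and 5.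
2. **Step 4 (ortho-lithiation/formylation).** Lithiation regioselectivity or MOM compatibility with n-BuLi may be poor.
   - Fallback: protect the catechol 5 as its diphenylmethylene ketal (Ph2CCl2) instead of bis-MOM. Formylate by Rieche formylation (Cl2CHOMe, TiCl4), which goes to the only unhindered position para to oxygen. Then continue with the Step 5 condensation and remove the ketal at the end with TFA/H2O.
3. **Step 6 (global MOM removal).** Aqueous HCl may cyclise the ortho-hydroxy reverse-prenyl group (to a dihydrobenzofuran) or add MeOH to the enone.
   - Fallback: use benzyl ethers instead of MOM in Step 3, and remove them at the end non-hydrogenolytically with BCl3·SMe2 and pentamethylbenzene (a cation scavenger), which avoids Brønsted-acid conditions and leaves the vinyl group intact.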